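**Plan**
- Cuts, in retrosynthetic order: the central C(sp2)–C(sp2) single bond of the (1E,3E)-buta-1,3-diene-1,4-diyl linker; the ring C4–vinyl bond; the C2–CH3 bond at the quaternary carbon; the ring-carbon–(4-methylpent-3-enyl) bond; the oxirane C–O bonds.
- Enabling feature: a C2 axis passes through the midpoint of the central diene single bond. Both cyclohex-3-en-1-ol rings (carbinol C1 R, quaternary C2 S) and both 3,3-dimethyloxirane rings (R) are identical, so a single (E)-alkenylstannane can be homocoupled.
- Forward order: the cyclohexene ring is bought as enone ketal 1. The chain is joined as homoprenyl (Negishi), then methyl (cuprate, enolate trapped as the regiodefined triflate), then the oxirane ring is formed (Shi), then the vinylstannane is attached (Stille), and the two C15 halves are joined last.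
- Stereochemistry: the carbinol comes from CBS reduction; the quaternary carbon from cuprate addition anti to the neighbouring silyloxy group; the oxirane from the D-fructose-derived Shi ketone; the E,E-diene from the (E)-bis-stannane with retention in both couplings.

Key step: step 10

Remark: 1 is taken as a catalogue compound, and the copper/lithium enolate of step 6 is written as its lithium salt.

**Step 1**
Reactants: 1 1,4-dioxaspiro[4.5]dec-6-en-8-one
Product: 2 7-iodo-1,4-dioxaspiro[4.5]dec-6-en-8-one
Conditions: I2, pyridine, CH2Cl2, 0 °C → rt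
Reagents that add atoms: iodine (II)
Why: Pyridine-mediated α-iodination of a cyclic enone (Johnson iodination, addition–iodination–elimination) should give the 2-iodoenone without touching the ketal; no stereocentre is formed.

**Step 2**
Reactants: 2 7-iodo-1,4-dioxaspiro[4.5]dec-6-en-8-one
Product: 3 (8R)-7-iodo-1,4-dioxaspiro[4.5]dec-6-en-8-ol
Conditions: (S)-Me-CBS (10 mol %), BH3·SMe2, THF, −20 °C; then MeOH, aq. work-up
Reagents that add atoms: none
Why: In the Corey–Bakshi–Shibata reduction the α-iodovinyl arm acts as the large group, so the (S)-oxazaborolidine should deliver hydride to the face that gives the (R)-allylic alcohol (catalyst control).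

**Step 3**
Reactants: 3 (8R)-7-iodo-1,4-dioxaspiro[4.5]dec-6-en-8-ol
Product: 4 tert-butyl{[(8R)-7-iodo-1,4-dioxaspiro[4.5]dec-6-en-8-yl]oxy}dimethylsilane
Conditions: TBSCl, imidazole, DMF, rt
Reagents that add atoms: tert-butyldimethylsilyl chloride (CC(C)(C)[Si](C)(C)Cl)
Why: Imidazole-promoted silylation of a secondary allylic alcohol is routine and the silyl ether later serves as the bulky group that steers the cuprate.

**Step 4**
Reactants: 4 tert-butyl{[(8R)-7-iodo-1,4-dioxaspiro[4.5]dec-6-en-8-yl]oxy}dimethylsilane; 5 5-bromo-2-methylpent-2-ene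
Product: 8 tert-butyldimethyl{[(8R)-7-(4-methylpent-3-en-1-yl)-1,4-dioxaspiro[4.5]dec-6-en-8-yl]oxy}silane, via (4-methylpent-3-enyl)magnesium bromide 6 (not isolated), via (4-methylpent-3-enyl)zinc chloride 7 (not isolated)
Conditions: 5, Mg, THF; ZnCl2, THF, 0 °C; then 4, Pd(dppf)Cl2 (5 mol %), THF, rt → 45 °C
Reagents that add atoms: none
Why: Negishi sp2–sp3 cross-coupling of a cyclic alkenyl iodide with a primary alkylzinc should proceed cleanly because the wide-bite-angle dppf ligand favours reductive elimination over β-hydride elimination; the stereocentre is not involved.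

**Step 5**
Reactants: 8 tert-butyldimethyl{[(8R)-7-(4-methylpent-3-en-1-yl)-1,4-dioxaspiro[4.5]dec-6-en-8-yl]oxy}silane
Product: 9 (4R)-4-[(tert-butyldimethylsilyl)oxy]-3-(4-methylpent-3-en-1-yl)cyclohex-2-en-1-one
Conditions: PPTS (cat.), acetone/H2O, 50 °C
Reagents that add atoms: water (O)
Why: Acid-catalysed hydrolysis of the allylic ketal through a stabilised allylic oxocarbenium ion should be mild enough to spare the TBS ether and the trisubstituted alkene, and the γ-stereocentre cannot epimerise.

**Step 6**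
Reactants: 9 (4R)-4-[(tert-butyldimethylsilyl)oxy]-3-(4-methylpent-3-en-1-yl)cyclohex-2-en-1-one
Product: 11 (3S,4R)-4-[(tert-butyldimethylsilyl)oxy]-3-methyl-3-(4-methylpent-3-en-1-yl)cyclohex-1-en-1-yl trifluoromethanesulfonate, via lithium enolate 10 (not isolated)
Conditions: MeLi, CuI, Et2O, −20 → 0 °C; then PhNTf2, THF, 0 °C → rt
Reagents that add atoms: lithium dimethylcuprate ([Li+].C[Cu-]C); N-phenylbis(trifluoromethanesulfonimide) (O=S(=O)(N(c1ccccc1)S(=O)(=O)C(F)(F)F)C(F)(F)F)
Why: Gilman cuprate conjugate addition to the β,β-disubstituted enone should place methyl axially on the face anti to the C4 silyloxy group (held pseudoaxial by A(1,2) strain with the C3 chain), setting the quaternary carbon with methyl trans to oxygen, and O-triflation of the regiodefined enolate (McMurry-type enol triflate formation) fixes the double bond next to the quaternary carbon.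

**Step 7**
Reactants: 11 (3S,4R)-4-[(tert-butyldimethylsilyl)oxy]-3-methyl-3-(4-methylpent-3-en-1-yl)cyclohex-1-en-1-yl trifluoromethanesulfonate
Product: 12 (3S,4R)-4-[(tert-butyldimethylsilyl)oxy]-3-{2-[(2R)-3,3-dimethyloxiran-2-yl]ethyl}-3-methylcyclohex-1-en-1-yl trifluoromethanesulfonate
Conditions: D-fructose-derived Shi ketone (30 mol %), Oxone, K2CO3, Bu4NHSO4, MeCN/DMM, aq. Na2B4O7–EDTA buffer, 0 °C
Reagents that add atoms: Oxone, potassium peroxymonosulfate ([K+].[O-]S(=O)(=O)OO)
Why: In the Shi asymmetric epoxidation the chiral dioxirane should attack the electron-rich trisubstituted alkene through the spiro transition state to give the (R)-oxirane (reagent control), while the electron-poor enol triflate alkene should not react.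

**Step 8**
Reactants: 12 (3S,4R)-4-[(tert-butyldimethylsilyl)oxy]-3-{2-[(2R)-3,3-dimethyloxiran-2-yl]ethyl}-3-methylcyclohex-1-en-1-yl trifluoromethanesulfonate; 13 (E)-1,2-bis(tributylstannyl)ethene
Product: 14 tert-butyl{[(1R,2S)-2-{2-[(2R)-3,3-dimethyloxiran-2-yl]ethyl}-2-methyl-4-[(E)-2-(tributylstannyl)ethenyl]cyclohex-3-en-1-yl]oxy}dimethylsilane
Conditions: 13 (3 equiv), Pd2(dba)3 (5 mol %), AsPh3, LiCl, NMP, rt → 40 °C
Reagents that add atoms: none
Why: Stille–Migita coupling of the alkenyl triflate with an excess of the bis-stannane should transfer one stannylvinyl unit with retention of E geometry, the excess suppressing a second coupling, and the oxirane and silyl ether are inert to Pd(0).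

**Step 9**
Reactants: 14 tert-butyl{[(1R,2S)-2-{2-[(2R)-3,3-dimethyloxiran-2-yl]ethyl}-2-methyl-4-[(E)-2-(tributylstannyl)ethenyl]cyclohex-3-en-1-yl]oxy}dimethylsilane
Product: 15 (1R,2S)-2-{2-[(2R)-3,3-dimethyloxiran-2-yl]ethyl}-2-methyl-4-[(E)-2-(tributylstannyl)ethenyl]cyclohex-3-en-1-ol
Conditions: TBAF, THF, rt → 40 °C
Reagents that add atoms: none
Why: Fluoride-driven desilylation should free the hindered secondary alcohol under basic, non-acidic conditions that leave the C(sp2)–Sn bond and the oxirane intact.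

**Step 10**
Reactants: 15 (1R,2S)-2-{2-[(2R)-3,3-dimethyloxiran-2-yl]ethyl}-2-methyl-4-[(E)-2-(tributylstannyl)ethenyl]cyclohex-3-en-1-ol (two molecules)
Product: 16 (1R,1'R,2S,2'S)-4,4'-[(1E,3E)-buta-1,3-diene-1,4-diyl]bis(2-{2-[(2R)-3,3-dimethyloxiran-2-yl]ethyl}-2-methylcyclohex-3-en-1-ol)
Conditions: CuCl (5 equiv), dry degassed DMF, 0 °C → rt, dark
Reagents that add atoms: none
Why: Sn-to-Cu transmetalation in DMF should turn the C(sp2)–SnBu3 bond of each molecule of 15 into an (E)-dienylcopper(I) species with loss of Bu3SnCl, and two such units should couple within a copper aggregate (formally 2 RCu → R–R + 2 Cu) with retention of both double-bond geometries. The closest known reaction type is the copper(I) chloride-mediated oxidative homocoupling of alkenylstannanes, a variant of the classical dimerisation of alkenylcopper reagents. No ring is closed and no stereocentre is formed or touched; the new bond is the central single bond of the (1E,3E)-diene. Because both partners are the same single enantiomer, only the C2-symmetric dimer can form, so no meso or cross-combination product can arise. The step needs chemoselectivity for the C–Sn bond and retention of E geometry: the neutral, aprotic, room-temperature conditions should spare the free secondary hydroxyls and the trisubstituted oxiranes, and the stannylated carbon is the only site that transmetalates.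

**Compound list**
1 | 1,4-dioxaspiro[4.5]dec-6-en-8-one | O=C1CCC2(OCCO2)C=C1 | starting material
2 | 7-iodo-1,4-dioxaspiro[4.5]dec-6-en-8-one | O=C1CCC2(OCCO2)C=C1I | intermediate
3 | (8R)-7-iodo-1,4-dioxaspiro[4.5]dec-6-en-8-ol | IC1=CC2(OCCO2)CC[C@H]1O | intermediate
4 | tert-butyl{[(8R)-7-iodo-1,4-dioxaspiro[4.5]dec-6-en-8-yl]oxy}dimethylsilane | IC1=CC2(OCCO2)CC[C@H]1O[Si](C)(C)C(C)(C)C | intermediate
5 | 5-bromo-2-methylpent-2-ene | CC(C)=CCCBr | starting material
6 | (4-methylpent-3-en-1-yl)magnesium bromide | CC(C)=CCC[Mg]Br | intermediate (not isolated)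
7 | (4-methylpent-3-en-1-yl)zinc chloride | CC(C)=CCC[Zn]Cl | intermediate (not isolated)
8 | tert-butyldimethyl{[(8R)-7-(4-methylpent-3-en-1-yl)-1,4-dioxaspiro[4.5]dec-6-en-8-yl]oxy}silane | CC(C)=CCCC1=CC2(OCCO2)CC[C@H]1O[Si](C)(C)C(C)(C)C | intermediate
9 | (4R)-4-[(tert-butyldimethylsilyl)oxy]-3-(4-methylpent-3-en-1-yl)cyclohex-2-en-1-one | CC(C)=CCCC1=CC(=O)CC[C@H]1O[Si](C)(C)C(C)(C)C | intermediate
10 | lithium (3S,4R)-4-[(tert-butyldimethylsilyl)oxy]-3-methyl-3-(4-methylpent-3-en-1-yl)cyclohex-1-en-1-olate | CC(C)=CCC[C@@]1(C)C=C(O[Li])CC[C@H]1O[Si](C)(C)C(C)(C)C | intermediate (not isolated)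
11 | (3S,4R)-4-[(tert-butyldimethylsilyl)oxy]-3-methyl-3-(4-methylpent-3-en-1-yl)cyclohex-1-en-1-yl trifluoromethanesulfonate | CC(C)=CCC[C@@]1(C)C=C(OS(=O)(=O)C(F)(F)F)CC[C@H]1O[Si](C)(C)C(C)(C)C | intermediate
12 | (3S,4R)-4-[(tert-butyldimethylsilyl)oxy]-3-{2-[(2R)-3,3-dimethyloxiran-2-yl]ethyl}-3-methylcyclohex-1-en-1-yl trifluoromethanesulfonate | CC1(C)O[C@@H]1CC[C@@]1(C)C=C(OS(=O)(=O)C(F)(F)F)CC[C@H]1O[Si](C)(C)C(C)(C)C | intermediate
13 | (E)-1,2-bis(tributylstannyl)ethene | CCCC[Sn](CCCC)(CCCC)/C=C/[Sn](CCCC)(CCCC)CCCC | starting material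
14 | tert-butyl{[(1R,2S)-2-{2-[(2R)-3,3-dimethyloxiran-2-yl]ethyl}-2-methyl-4-[(E)-2-(tributylstannyl)ethenyl]cyclohex-3-en-1-yl]oxy}dimethylsilane | CC1(C)O[C@@H]1CC[C@@]1(C)C=C(/C=C/[Sn](CCCC)(CCCC)CCCC)CC[C@H]1O[Si](C)(C)C(C)(C)C | intermediate
15 | (1R,2S)-2-{2-[(2R)-3,3-dimethyloxiran-2-yl]ethyl}-2-methyl-4-[(E)-2-(tributylstannyl)ethenyl]cyclohex-3-en-1-ol | CC1(C)O[C@@H]1CC[C@@]1(C)C=C(/C=C/[Sn](CCCC)(CCCC)CCCC)CC[C@H]1O | intermediate
16 | (1R,1'R,2S,2'S)-4,4'-[(1E,3E)-buta-1,3-diene-1,4-diyl]bis(2-{2-[(2R)-3,3-dimethyloxiran-2-yl]ethyl}-2-methylcyclohex-3-en-1-ol) | CC1(C)O[C@@H]1CC[C@@]1(C)C=C(/C=C/C=C/C2=C[C@](C)(CC[C@H]3OC3(C)C)[C@H](O)CC2)CC[C@H]1O | target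

**Totals**
Total step count: 10. Longest linear sequence: 10 steps (1 → 16); 5 and 13 are bought.

**Steps most likely to fail**

Step 10. Transmetalation of the tributylstannyl group to copper may be slow, so that protodestannylation competes, and the copper salts may act as Lewis acids and open the oxiranes. The fallback sets out from 15 and replaces the oxidative homocoupling by a palladium cross-coupling of two differently activated halves. One portion of 15 is treated with I2 (NaHCO3, CH2Cl2, 0 °C) to give, by iododestannylation with retention, the vinyl iodide (1R,2S)-2-{2-[(2R)-3,3-dimethyloxiran-2-yl]ethyl}-4-[(E)-2-iodoethenyl]-2-methylcyclohex-3-en-1-ol F1. Stille–Migita coupling of this iodide with a second portion of 15 (Pd2(dba)3, AsPh3, NMP, rt) should form the same central bond, and the route is rejoined at 16.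

Step 6. Addition at the hindered β-carbon may be slow, face selectivity may leak, and proton transfer between enolate and ketone before O-sulfonylation may erode the regiochemistry. The fallback sets out from 9 and separates C–C bond formation from triflation. TMSCl-accelerated addition of Me2CuLi (THF, −78 °C) should give the silyl enol ether tert-butyldimethyl{[(1R,2S)-2-methyl-2-(4-methylpent-3-en-1-yl)-4-[(trimethylsilyl)oxy]cyclohex-3-en-1-yl]oxy}silane F2, which can be purified from any diastereomer. MeLi (THF, 0 °C) then regenerates the enolate regiospecifically, so the route is rejoined at 10, which is triflated with PhNTf2 to 11 as in step 6.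

Step 8. The dienylstannane product may couple a second time with triflate to give the symmetrical triene, and it may lose tin on purification. The fallback sets out from 12 and builds the stannane by hydrometalation of an alkyne instead. Sonogashira coupling of 12 with ethynyltrimethylsilane (Pd(PPh3)4, CuI, Et3N, DMF, rt) should give tert-butyl{[(1R,2S)-2-{2-[(2R)-3,3-dimethyloxiran-2-yl]ethyl}-2-methyl-4-[(trimethylsilyl)ethynyl]cyclohex-3-en-1-yl]oxy}dimethylsilane F3. K2CO3 in MeOH should then give the terminal enyne tert-butyl{[(1R,2S)-2-{2-[(2R)-3,3-dimethyloxiran-2-yl]ethyl}-4-ethynyl-2-methylcyclohex-3-en-1-yl]oxy}dimethylsilane F4. Palladium-catalysed syn-hydrostannation (Bu3SnH, PdCl2(PPh3)2, THF, 0 °C) should place tin on the terminal carbon, and the route is rejoined at 14.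

**Further compounds**
F1 | step 10 | (1R,2S)-2-{2-[(2R)-3,3-dimethyloxiran-2-yl]ethyl}-4-[(E)-2-iodoethenyl]-2-methylcyclohex-3-en-1-ol | CC1(C)O[C@@H]1CC[C@@]1(C)C=C(/C=C/I)CC[C@H]1O
F2 | step 6 | tert-butyldimethyl{[(1R,2S)-2-methyl-2-(4-methylpent-3-en-1-yl)-4-[(trimethylsilyl)oxy]cyclohex-3-en-1-yl]oxy}silane | CC(C)=CCC[C@@]1(C)C=C(O[Si](C)(C)C)CC[C@H]1O[Si](C)(C)C(C)(C)C
F3 | step 8 | tert-butyl{[(1R,2S)-2-{2-[(2R)-3,3-dimethyloxiran-2-yl]ethyl}-2-methyl-4-[(trimethylsilyl)ethynyl]cyclohex-3-en-1-yl]oxy}dimethylsilane | CC1(C)O[C@@H]1CC[C@@]1(C)C=C(C#C[Si](C)(C)C)CC[C@H]1O[Si](C)(C)C(C)(C)C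
F4 | step 8 | tert-butyl{[(1R,2S)-2-{2-[(2R)-3,3-dimethyloxiran-2-yl]ethyl}-4-ethynyl-2-methylcyclohex-3-en-1-yl]oxy}dimethylsilane | CC1(C)O[C@@H]1CC[C@@]1(C)C=C(C#C)CC[C@H]1O[Si](C)(C)C(C)(C)C
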